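I started from the charges. South-east and north-west held the same substrate, reagent and initiator as the epsilon and alpha runs, and differed from those runs and from each other in the scavenger: 0.500 equiv and 1.00 equiv, against 0.65 equiv and 1.3 equiv. They also differed from those runs in time: both were asked at 15 min, and the last reading of each earlier run stood at 10.0 min.

| setting | epsilon | alpha | south-east | north-west |
|---|---|---|---|---|
| substrate | 0.25 M | 0.25 M | 0.25 M | 0.25 M |
| reagent | 1 equiv | 1 equiv | 1.00 equiv | 1.00 equiv |
| scavenger | 0.65 equiv | 1.3 equiv | 0.500 equiv | 1.00 equiv |
| initiator | 2.5 mol% | 2.5 mol% | 2.5 mol% | 2.5 mol% |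
| remark | run made earlier | run made earlier |  |  |
| time |  |  | 15 min | 15 min |

| run | time / min | substrate / % | target / % |
|---|---|---|---|
| epsilon | 1.50 | 66.2 | 27.7 |
| epsilon | 3.00 | 47.0 | 48.6 |
| epsilon | 5.00 | 29.6 | 68.2 |
| epsilon | 6.00 | 22.4 | 72.3 |
| epsilon | 8.00 | 15.1 | 82.3 |
| epsilon | 10.0 | 9.1 | 87.4 |
| alpha | 0.500 | 86.8 | 11.7 |
| alpha | 1.50 | 70.3 | 30.6 |
| alpha | 3.00 | 48.1 | 51.1 |
| alpha | 5.00 | 29.4 | 67.3 |
| alpha | 6.00 | 24.9 | 75.3 |
| alpha | 8.00 | 16.1 | 84.4 |
| alpha | 10.0 | 10.4 | 91.2 |

(each reading ± 1 percentage point)

* part of the substrate that has reacted at the end, south-east
* part of the substrate that has reacted at the end, north-west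
* what raising the equivalents of scavenger from its lowest to its highest value here does to the part of the substrate that has reacted (changes below 5 percentage points count as none) (it falls / no change / it rises)

- what has gone from substrate into another species counts as reacted, even if it can come back

I worked with the fraction left, not the fraction made, and I read it two ways. The first way took the substrate reading itself at the last reading of each run:

k = ln([substrate] at the start / [substrate] at time t) / t
epsilon: 0.240 /min
alpha: 0.226 /min

The second way took as left whatever was not yet target:

epsilon: 0.207 /min
alpha: 0.243 /min

The two ways parted by less in the alpha run than in the epsilon run. So I added substrate and target over each run. They averaged 99.7% in the alpha run but 96.0% in the epsilon run. In the epsilon run the second way therefore cheated: it counted as left a part that was neither substrate nor target, and the question counts that part as reacted.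

I kept the first way. Its two readings, taken at scavenger charges differing by a factor of 2.00, gave a mean pseudo-first-order constant, the decay constant of the substrate, of 0.233 /min. For both flasks, although south-east lay below the scavenger charges tried:

left = exp(−k t) = 3.03%, reacted 97.0%

The forecast gave 96.5% (88% to 99%) for south-east, below my figure, 97% (94.5% to 99%) for north-west, and no change, since “doubling the scavenger does nothing to the rate”.

The simulation gave 95.9% for south-east and 96.9% for north-west, a change of 1 percentage point, so no change.

    initiator → 2 initiating radical (k = 1.63 × 10⁻⁴ /s)
    substrate + initiating radical → capped initiator + first chain carrier (k = 1.22 × 10⁶ /M/s)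
    reagent + first chain carrier ⇌ target + second chain carrier (K = 4.24, k = 17100 /M/s)
    substrate + second chain carrier → released group + first chain carrier (k = 90100 /M/s)
    2 second chain carrier → ended chains (k = 5.00 × 10⁸ /M/s)
    substrate + released group ⇌ idle adduct, settled at all times (K = 9.60 /M)
    scavenger + released group → scavenged by-product (k = 0.774 /M/s)

North-west ended with 3.1% of its substrate left, against my 3.03%, and its 3.1% read back as a constant of 0.232 /min. I then took the north-west flask and stopped it at 4.0 min, with every amount held. The same constant gave:

left = exp(−k t) = 39.4%

That flask held 37.8% of its substrate at that time, and 43% of its scavenger was still free. The part of its substrate that had reacted was 62.2%.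

The numbers in the tables are calculated from invented constants; the scatter is artificial.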